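## Retrosynthetic overview

1. Numbering as in carotenoids: ring A (triol cyclohexane) C1–C6, then C7=C8, ring B (butenolide) C9–C10–C11 with C19 as the lactone C=O, chain C12–C15, then C15', C12'–C7', ring C (cyclohexene) C6'–C1'.
2. Two sp2–sp2 single bonds are cut, C12'–C15' (centre of the tetraene) and C8–C9 (vinyl to lactone α-carbon). This gives a ring-A vinylstannane (C11), a 3-bromo-5-ylidenebutenolide trienylboronate core (C10) and a ring-C dienynyl iodide (C16). The three are joined in one pot, Stille first at C8–C9, then Suzuki–Miyaura at C12'–C15'.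
3. Enabling feature: C9 of ring B sits α to the lactone C=O and takes a bromide that reacts with zerovalent palladium without base, while C15' at the far end of the same triene can carry a boronate that stays silent until base is added. In addition the tetraene C9'=C10'–C11'=C12'–C15'=C15–C14=C13 is locally symmetric about C12'–C15' (two (E)-CH=CH–CH=C(CH3) units), so both flanks of that bond come from one enynol by two Takai-type one-carbon olefinations.
4. Ring order: rings A and C are both taken from (4R,6R)-actinol; ring B is closed third, by Sonogashira coupling/5-exo-dig lactonisation, before the key step; the key step closes no ring.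
5. Stereocentres: C3' from actinol; C3 by Mitsunobu inversion of actinol; C5 and C6 by hydroxyl-directed epoxidation, then opening by water at C5 with inversion.

Key step: step 20

Remark: the target is read as (3R,5S,6S,3'R), so the ring-A carbinol C3 has the opposite spatial sense to C3' and C4 of actinol must be inverted for ring A; (4R,6R)-actinol, (E)-3-methylpent-2-en-4-yn-1-ol, propiolic acid, ethynyltrimethylsilane and Cl2CHBpin are taken as purchasable.

## Route

### Ring-C iodide (left half)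

Step 1
Reactants: 1 (4R,6R)-4-hydroxy-2,2,6-trimethylcyclohexanone (actinol)
Product: 2 (4R,6R)-4-[(tert-butyldimethylsilyl)oxy]-2,2,6-trimethylcyclohexanone
Conditions: TBSCl, imidazole, DMF, 23 °C
Reagents that add atoms: tert-butyldimethylsilyl chloride, CC(C)(C)[Si](C)(C)Cl
Why: Standard silylation of the only hydroxyl protects C4–OH for the strongly basic step that follows, and no stereocentre is touched.

Step 2
Reactants: 2 (4R,6R)-4-[(tert-butyldimethylsilyl)oxy]-2,2,6-trimethylcyclohexanone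
Product: 3 (4R)-4-[(tert-butyldimethylsilyl)oxy]-2,6,6-trimethylcyclohex-1-en-1-yl trifluoromethanesulfonate
Conditions: LDA, THF, −78 °C; then PhNTf2, −78 → 0 °C
Reagents that add atoms: N-phenylbis(trifluoromethanesulfonimide), O=S(=O)(N(c1ccccc1)S(=O)(=O)C(F)(F)F)C(F)(F)F
Why: Enol triflate formation: only C6 carries an α-hydrogen, so a single fully substituted lithium enolate forms and is O-sulfonylated, which removes the C6 stereocentre on purpose and leaves C4 unchanged.

Step 3
Reactants: 3 (4R)-4-[(tert-butyldimethylsilyl)oxy]-2,6,6-trimethylcyclohex-1-en-1-yl trifluoromethanesulfonate; 4 (2E)-3-methylpent-2-en-4-yn-1-ol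
Product: 5 (2E)-5-[(4R)-4-[(tert-butyldimethylsilyl)oxy]-2,6,6-trimethylcyclohex-1-en-1-yl]-3-methylpent-2-en-4-yn-1-ol
Conditions: Pd(PPh3)4 (5 mol%), CuI (10 mol%), i-Pr2NH, DMF, 23 → 40 °C
Reagents that add atoms: none
Why: Sonogashira coupling of the vinyl triflate with the terminal alkyne of 4 forms the C6'–C7' bond and carries the E trisubstituted alkene through unchanged.

Step 4
Reactants: 5 (2E)-5-[(4R)-4-[(tert-butyldimethylsilyl)oxy]-2,6,6-trimethylcyclohex-1-en-1-yl]-3-methylpent-2-en-4-yn-1-ol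
Product: 6 (2E)-5-[(4R)-4-[(tert-butyldimethylsilyl)oxy]-2,6,6-trimethylcyclohex-1-en-1-yl]-3-methylpent-2-en-4-ynal
Conditions: MnO2 (activated), CH2Cl2, 23 °C
Reagents that add atoms: none
Why: Chemoselective MnO2 oxidation of the allylic primary alcohol should leave the silyl ether, the alkyne and the E alkene untouched.

Step 5
Reactants: 6 (2E)-5-[(4R)-4-[(tert-butyldimethylsilyl)oxy]-2,6,6-trimethylcyclohex-1-en-1-yl]-3-methylpent-2-en-4-ynal
Product: 7 tert-butyl{[(1R)-4-[(3E,5E)-6-iodo-3-methylhexa-3,5-dien-1-yn-1-yl]-3,5,5-trimethylcyclohex-3-en-1-yl]oxy}dimethylsilane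
Conditions: CrCl2, CHI3, THF/1,4-dioxane, 0 → 23 °C, dark
Reagents that add atoms: iodoform, IC(I)I
Why: Takai iodo-olefination: the geminal dichromium species from CHI3 and CrCl2 adds to the aldehyde and eliminates to the (E)-iodoalkene, which installs C12' as the electrophilic terminus.

Step 6
Reactants: 7 tert-butyl{[(1R)-4-[(3E,5E)-6-iodo-3-methylhexa-3,5-dien-1-yn-1-yl]-3,5,5-trimethylcyclohex-3-en-1-yl]oxy}dimethylsilane
Product: 8 (1R)-4-[(3E,5E)-6-iodo-3-methylhexa-3,5-dien-1-yn-1-yl]-3,5,5-trimethylcyclohex-3-en-1-ol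
Conditions: HF·pyridine, pyridine, THF, 0 → 23 °C, dark
Reagents that add atoms: none
Why: Buffered fluoride cleavage of the secondary silyl ether (deprotection) should leave the dienyl iodide and the enyne intact, so that the key step can deliver the free target.

### Boronate core with ring B

Step 7
Reactants: 4 (2E)-3-methylpent-2-en-4-yn-1-ol
Product: 9 (2E)-3-methylpent-2-en-4-ynal
Conditions: MnO2 (activated), CH2Cl2, 23 °C; used as a solution
Reagents that add atoms: none
Why: Allylic MnO2 oxidation as in step 4; the volatile enynal is not concentrated.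

Step 8
Reactants: 9 (2E)-3-methylpent-2-en-4-ynal
Product: 10 4,4,5,5-tetramethyl-2-[(1E,3E)-4-methylhexa-1,3-dien-5-yn-1-yl]-1,3,2-dioxaborolane
Conditions: CrCl2, LiI, Cl2CHBpin, THF, 23 °C
Reagents that add atoms: 2-(dichloromethyl)-4,4,5,5-tetramethyl-1,3,2-dioxaborolane, CC1(C)OB(C(Cl)Cl)OC1(C)C
Why: Boron variant of the Takai olefination: LiI turns the dichloride into the diiodide, CrCl2 forms the geminal dichromium reagent, and addition to the enal with elimination gives the (E)-alkenylboronate, installing C15' as the nucleophilic terminus.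

Step 9
Reactants: 11 propiolic acid
Product: 12 (2E)-2,3-dibromoprop-2-enoic acid
Conditions: Br2, CHCl3, 0 → 23 °C, dark
Reagents that add atoms: bromine, BrBr
Why: Ionic anti-addition of bromine across the alkyne gives the (E)-dibromide, in which the β-bromine is cis to the carboxyl group as the later ring closure requires.

Step 10
Reactants: 12 (2E)-2,3-dibromoprop-2-enoic acid; 10 4,4,5,5-tetramethyl-2-[(1E,3E)-4-methylhexa-1,3-dien-5-yn-1-yl]-1,3,2-dioxaborolane
Product: 14 (5Z)-3-bromo-5-[(2E,4E)-2-methyl-5-(4,4,5,5-tetramethyl-1,3,2-dioxaborolan-2-yl)penta-2,4-dien-1-ylidene]furan-2(5H)-one, via bromo-enynoic acid 13 (not isolated)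
Conditions: PdCl2(PPh3)2 (5 mol%), CuI (10 mol%), Et3N, MeCN, 23 °C, dark
Reagents that add atoms: none
Why: Tandem Sonogashira coupling/lactonisation: palladium inserts into the more electrophilic β-C–Br bond, the copper acetylide of 10 couples with retention, and the carboxylate of 13 adds 5-exo-dig and anti across the metal-activated alkyne to close ring B with the Z exocyclic alkene, while amine and carboxylate bases do not activate the pinacol boronate and the α-bromide stays.

### Ring-A stannane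

Step 11
Reactants: 1 (4R,6R)-4-hydroxy-2,2,6-trimethylcyclohexanone (actinol)
Product: 15 (4S,6R)-2,2,6-trimethyl-4-[(4-nitrobenzoyl)oxy]cyclohexanone
Conditions: 4-nitrobenzoic acid, PPh3, DIAD, toluene/THF, 0 → 23 °C
Reagents that add atoms: 4-nitrobenzoic acid, OC(=O)c1ccc(cc1)[N+](=O)[O-]
Why: Mitsunobu reaction: the C4 hydroxyl is activated as the oxyphosphonium ion and displaced by 4-nitrobenzoate in an SN2 process, which inverts C4 from R to S.

Step 12
Reactants: 15 (4S,6R)-2,2,6-trimethyl-4-[(4-nitrobenzoyl)oxy]cyclohexanone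
Product: 16 (4S,6R)-4-hydroxy-2,2,6-trimethylcyclohexanone
Conditions: K2CO3 (0.2 equiv), MeOH, 0 °C
Reagents that add atoms: none
Why: Base-catalysed transesterification releases the inverted alcohol; C6, the only epimerisable centre, already holds the more stable cis arrangement and is removed in step 14.

Step 13
Reactants: 16 (4S,6R)-4-hydroxy-2,2,6-trimethylcyclohexanone
Product: 17 (4S,6R)-4-[(tert-butyldimethylsilyl)oxy]-2,2,6-trimethylcyclohexanone
Conditions: TBSCl, imidazole, DMF, 23 °C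
Reagents that add atoms: tert-butyldimethylsilyl chloride, CC(C)(C)[Si](C)(C)Cl
Why: Silylation as in step 1.

Step 14
Reactants: 17 (4S,6R)-4-[(tert-butyldimethylsilyl)oxy]-2,2,6-trimethylcyclohexanone
Product: 18 (4S)-4-[(tert-butyldimethylsilyl)oxy]-2,6,6-trimethylcyclohex-1-en-1-yl trifluoromethanesulfonate
Conditions: LDA, THF, −78 °C; then PhNTf2, −78 → 0 °C
Reagents that add atoms: N-phenylbis(trifluoromethanesulfonimide), O=S(=O)(N(c1ccccc1)S(=O)(=O)C(F)(F)F)C(F)(F)F
Why: Regiodefined enol triflate formation as in step 2, giving the enantiomer of 3.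

Step 15
Reactants: 18 (4S)-4-[(tert-butyldimethylsilyl)oxy]-2,6,6-trimethylcyclohex-1-en-1-yl trifluoromethanesulfonate; 19 ethynyltrimethylsilane
Product: 20 tert-butyldimethyl{[(1S)-3,5,5-trimethyl-4-[(trimethylsilyl)ethynyl]cyclohex-3-en-1-yl]oxy}silane
Conditions: Pd(PPh3)4 (5 mol%), CuI (10 mol%), i-Pr2NH, DMF, 40 °C
Reagents that add atoms: none
Why: Sonogashira coupling of the hindered vinyl triflate with a small silyl-capped alkyne attaches C7 and C8 to C6.

Step 16
Reactants: 20 tert-butyldimethyl{[(1S)-3,5,5-trimethyl-4-[(trimethylsilyl)ethynyl]cyclohex-3-en-1-yl]oxy}silane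
Product: 21 (1S)-4-ethynyl-3,5,5-trimethylcyclohex-3-en-1-ol
Conditions: TBAF (2.5 equiv), THF, 23 °C
Reagents that add atoms: none
Why: Fluoride cleaves both the alkynyl C–Si and the O–Si bond (global desilylation) and frees the homoallylic hydroxyl that directs the next step.

Step 17
Reactants: 21 (1S)-4-ethynyl-3,5,5-trimethylcyclohex-3-en-1-ol
Product: 22 (1R,3R,6R)-6-ethynyl-1,5,5-trimethyl-7-oxabicyclo[4.1.0]heptan-3-ol (oxirane oxygen cis to the hydroxyl)
Conditions: VO(acac)2 (5 mol%), t-BuOOH, CH2Cl2, 0 → 23 °C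
Reagents that add atoms: tert-butyl hydroperoxide, CC(C)(C)OO
Why: Hydroxyl-directed epoxidation: the C3 alkoxide binds the vanadium peroxo complex and delivers oxygen to the alkene face cis to itself, which sets C5 and C6 relative to C3, and the alkyne is inert.

Step 18
Reactants: 22 (1R,3R,6R)-6-ethynyl-1,5,5-trimethyl-7-oxabicyclo[4.1.0]heptan-3-ol
Product: 23 (1R,2S,4R)-1-ethynyl-2,6,6-trimethylcyclohexane-1,2,4-triol
Conditions: HClO4 (cat.), THF/H2O, 0 → 23 °C
Reagents that add atoms: water, O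
Why: Acid-catalysed epoxide hydrolysis: water should open the protonated oxirane at C5 with inversion, because C6 is shielded by the quaternary C1 and its cation is destabilised by the ethynyl group, giving the trans-5,6-diol with C6 retained.

Step 19
Reactants: 23 (1R,2S,4R)-1-ethynyl-2,6,6-trimethylcyclohexane-1,2,4-triol
Product: 24 (1S,2S,4R)-2,6,6-trimethyl-1-[(E)-2-(tributylstannyl)ethenyl]cyclohexane-1,2,4-triol
Conditions: Bu3SnH, PdCl2(PPh3)2 (2 mol%), THF, 0 °C
Reagents that add atoms: tributyltin hydride, CCCC[SnH](CCCC)CCCC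
Why: Palladium-catalysed syn-hydrostannylation of the terminal alkyne: tin goes to the terminal carbon because the internal position is blocked by the fully substituted carbinol centre, giving the (E)-vinylstannane.

### Key step

Step 20
Reactants: 24 (1S,2S,4R)-2,6,6-trimethyl-1-[(E)-2-(tributylstannyl)ethenyl]cyclohexane-1,2,4-triol; 14 (5Z)-3-bromo-5-[(2E,4E)-2-methyl-5-(4,4,5,5-tetramethyl-1,3,2-dioxaborolan-2-yl)penta-2,4-dien-1-ylidene]furan-2(5H)-one; 8 (1R)-4-[(3E,5E)-6-iodo-3-methylhexa-3,5-dien-1-yn-1-yl]-3,5,5-trimethylcyclohex-3-en-1-ol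
Product: 26 (5Z)-5-[(2E,4E,6E,8E)-11-[(4R)-4-hydroxy-2,6,6-trimethylcyclohex-1-en-1-yl]-2,9-dimethylundeca-2,4,6,8-tetraen-10-yn-1-ylidene]-3-[(E)-2-[(1S,2S,4R)-1,2,4-trihydroxy-2,6,6-trimethylcyclohexyl]ethenyl]furan-2(5H)-one (the target), via right-half dienylboronate 25 (not isolated)
Conditions: 24 (1.05 equiv), 14, Pd2(dba)3 (2.5 mol%), AsPh3 (20 mol%), THF/DMF, 45 °C, dark, Ar; then 8, Pd(OAc)2 (5 mol%), SPhos (10 mol%), degassed 3 M aq K3PO4, 23 °C
Reagents that add atoms: none
Why: In stage 1 zerovalent palladium inserts into the C9–Br bond of 14 (the only carbon–halogen bond present), the alkenyl group of 24 is transferred from tin with retention and reductive elimination forms C8–C9, while the boronate at C15' cannot transmetalate without an oxygen base and survives as 25. In stage 2 oxidative addition into the C12'–I bond of 8, phosphate-triggered transmetalation of the boronate of 25 and reductive elimination form the C12'–C15' bond, joining the C21 right half to the C16 left half. The closest known reaction type is the one-pot sequential Stille/Suzuki–Miyaura three-component coupling of polyene building blocks that carry two orthogonal cross-coupling handles. No ring is closed and no stereocentre is created; all four stereocentres and all alkene geometries come in with 24, 14 and 8, and both couplings proceed with retention at sp2 carbon. The step needs site selectivity (bromide before boronate), secured by leaving out base in stage 1 and by consuming the bromide fully before base is added, which also prevents head-to-tail oligomerisation of 14. It also needs survival of the enol lactone and the four free hydroxyls, for which a mild phosphate base at 23 °C with exclusion of light and oxygen is chosen.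

## Compound list

1 | (4R,6R)-4-hydroxy-2,2,6-trimethylcyclohexanone (actinol) | C[C@H]1C(=O)C(C)(C)C[C@H](O)C1 | starting material
2 | (4R,6R)-4-[(tert-butyldimethylsilyl)oxy]-2,2,6-trimethylcyclohexanone | C[C@H]1C(=O)C(C)(C)C[C@H](O[Si](C)(C)C(C)(C)C)C1 | intermediate
3 | (4R)-4-[(tert-butyldimethylsilyl)oxy]-2,6,6-trimethylcyclohex-1-en-1-yl trifluoromethanesulfonate | CC1=C(OS(=O)(=O)C(F)(F)F)C(C)(C)C[C@H](O[Si](C)(C)C(C)(C)C)C1 | intermediate
4 | (2E)-3-methylpent-2-en-4-yn-1-ol | C#C/C(C)=C/CO | starting material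
5 | (2E)-5-[(4R)-4-[(tert-butyldimethylsilyl)oxy]-2,6,6-trimethylcyclohex-1-en-1-yl]-3-methylpent-2-en-4-yn-1-ol | CC1=C(C#C/C(C)=C/CO)C(C)(C)C[C@H](O[Si](C)(C)C(C)(C)C)C1 | intermediate
6 | (2E)-5-[(4R)-4-[(tert-butyldimethylsilyl)oxy]-2,6,6-trimethylcyclohex-1-en-1-yl]-3-methylpent-2-en-4-ynal | CC1=C(C#C/C(C)=C/C=O)C(C)(C)C[C@H](O[Si](C)(C)C(C)(C)C)C1 | intermediate
7 | tert-butyl{[(1R)-4-[(3E,5E)-6-iodo-3-methylhexa-3,5-dien-1-yn-1-yl]-3,5,5-trimethylcyclohex-3-en-1-yl]oxy}dimethylsilane | CC1=C(C#C/C(C)=C/C=C/I)C(C)(C)C[C@H](O[Si](C)(C)C(C)(C)C)C1 | intermediate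
8 | (1R)-4-[(3E,5E)-6-iodo-3-methylhexa-3,5-dien-1-yn-1-yl]-3,5,5-trimethylcyclohex-3-en-1-ol | CC1=C(C#C/C(C)=C/C=C/I)C(C)(C)C[C@H](O)C1 | intermediate
9 | (2E)-3-methylpent-2-en-4-ynal | C#C/C(C)=C/C=O | intermediate
10 | 4,4,5,5-tetramethyl-2-[(1E,3E)-4-methylhexa-1,3-dien-5-yn-1-yl]-1,3,2-dioxaborolane | C#C/C(C)=C/C=C/B1OC(C)(C)C(C)(C)O1 | intermediate
11 | propiolic acid | C#CC(=O)O | starting material
12 | (2E)-2,3-dibromoprop-2-enoic acid | OC(=O)/C(Br)=C\Br | intermediate
13 | (2E,6E,8E)-2-bromo-6-methyl-9-(4,4,5,5-tetramethyl-1,3,2-dioxaborolan-2-yl)nona-2,6,8-trien-4-ynoic acid | OC(=O)/C(Br)=C\C#C/C(C)=C/C=C/B1OC(C)(C)C(C)(C)O1 | intermediate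
14 | (5Z)-3-bromo-5-[(2E,4E)-2-methyl-5-(4,4,5,5-tetramethyl-1,3,2-dioxaborolan-2-yl)penta-2,4-dien-1-ylidene]furan-2(5H)-one | CC1(C)OB(/C=C/C=C(C)/C=C2C=C(Br)C(=O)O/2)OC1(C)C | intermediate
15 | (4S,6R)-2,2,6-trimethyl-4-[(4-nitrobenzoyl)oxy]cyclohexanone | C[C@H]1C(=O)C(C)(C)C[C@@H](OC(=O)c2ccc(cc2)[N+](=O)[O-])C1 | intermediate
16 | (4S,6R)-4-hydroxy-2,2,6-trimethylcyclohexanone | C[C@H]1C(=O)C(C)(C)C[C@@H](O)C1 | intermediate
17 | (4S,6R)-4-[(tert-butyldimethylsilyl)oxy]-2,2,6-trimethylcyclohexanone | C[C@H]1C(=O)C(C)(C)C[C@@H](O[Si](C)(C)C(C)(C)C)C1 | intermediate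
18 | (4S)-4-[(tert-butyldimethylsilyl)oxy]-2,6,6-trimethylcyclohex-1-en-1-yl trifluoromethanesulfonate | CC1=C(OS(=O)(=O)C(F)(F)F)C(C)(C)C[C@@H](O[Si](C)(C)C(C)(C)C)C1 | intermediate
19 | ethynyltrimethylsilane | C#C[Si](C)(C)C | starting material
20 | tert-butyldimethyl{[(1S)-3,5,5-trimethyl-4-[(trimethylsilyl)ethynyl]cyclohex-3-en-1-yl]oxy}silane | CC1=C(C#C[Si](C)(C)C)C(C)(C)C[C@@H](O[Si](C)(C)C(C)(C)C)C1 | intermediate
21 | (1S)-4-ethynyl-3,5,5-trimethylcyclohex-3-en-1-ol | CC1=C(C#C)C(C)(C)C[C@@H](O)C1 | intermediate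
22 | (1R,3R,6R)-6-ethynyl-1,5,5-trimethyl-7-oxabicyclo[4.1.0]heptan-3-ol (oxirane oxygen cis to OH) | C#C[C@]1(O2)C(C)(C)C[C@@H](O)C[C@]12C | intermediate
23 | (1R,2S,4R)-1-ethynyl-2,6,6-trimethylcyclohexane-1,2,4-triol | C#C[C@]1(O)C(C)(C)C[C@@H](O)C[C@]1(C)O | intermediate
24 | (1S,2S,4R)-2,6,6-trimethyl-1-[(E)-2-(tributylstannyl)ethenyl]cyclohexane-1,2,4-triol | CCCC[Sn](CCCC)(CCCC)/C=C/[C@]1(O)C(C)(C)C[C@@H](O)C[C@]1(C)O | intermediate
25 | (5Z)-5-[(2E,4E)-2-methyl-5-(4,4,5,5-tetramethyl-1,3,2-dioxaborolan-2-yl)penta-2,4-dien-1-ylidene]-3-[(E)-2-[(1S,2S,4R)-1,2,4-trihydroxy-2,6,6-trimethylcyclohexyl]ethenyl]furan-2(5H)-one | CC1(C)OB(/C=C/C=C(C)/C=C2C=C(/C=C/[C@]3(O)C(C)(C)C[C@@H](O)C[C@]3(C)O)C(=O)O/2)OC1(C)C | intermediate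
26 | (5Z)-5-[(2E,4E,6E,8E)-11-[(4R)-4-hydroxy-2,6,6-trimethylcyclohex-1-en-1-yl]-2,9-dimethylundeca-2,4,6,8-tetraen-10-yn-1-ylidene]-3-[(E)-2-[(1S,2S,4R)-1,2,4-trihydroxy-2,6,6-trimethylcyclohexyl]ethenyl]furan-2(5H)-one | CC1=C(C#C/C(C)=C/C=C/C=C/C=C(C)/C=C2C=C(/C=C/[C@]3(O)C(C)(C)C[C@@H](O)C[C@]3(C)O)C(=O)O/2)C(C)(C)C[C@H](O)C1 | target

## Step count and risks

Total step count: 20. Longest linear sequence: 10 steps (1 → 15 → 16 → 17 → 18 → 20 → 21 → 22 → 23 → 24 → 26, steps 11 to 20).

The three steps most likely to fail: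

**Step 20 (key step).** What may go wrong: premature transmetalation of the boronate in stage 1 with head-to-tail oligomerisation of 14, or opening of the enol lactone and protodeboronation under the aqueous base of stage 2. The fallback forms the C12'–C15' bond by a base-free Stille coupling and introduces the two one-carbon termini later. It sets out from 12, 4, 24 and 7 and comes back at 26.
- Tandem Sonogashira coupling/lactonisation of 12 with enynol 4 (PdCl2(PPh3)2, CuI, Et3N) should give (5Z)-3-bromo-5-[(2E)-4-hydroxy-2-methylbut-2-en-1-ylidene]furan-2(5H)-one F1.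
- Stille coupling of F1 with 24 (Pd2(dba)3, AsPh3) should give the ring-A butenolide allylic alcohol F2.
- MnO2 should oxidise F2 to the enal F3, and Takai iodo-olefination (CHI3, CrCl2) should give the right-half dienyl iodide F4.
- In parallel, 7 is converted by iodine–lithium exchange (t-BuLi, −78 °C) and Bu3SnCl into the dienylstannane F5.
- Stille coupling of F4 with F5 (Pd2(dba)3, AsPh3, DMF, 23 °C) should give the 3'-O-silyl ether F6 of the target, and HF·pyridine should release 26.

**Step 18.** What may go wrong: water opens the oxirane at the propargylic carbon C6 instead of C5, which would give the wrong trans-diol.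

**Step 17.** What may go wrong: poor facial selectivity of oxygen delivery (non-directed epoxidation trans to the hydroxyl competes) or oxidation of the carbinol.

## Further compounds

F1 | step 20 | (5Z)-3-bromo-5-[(2E)-4-hydroxy-2-methylbut-2-en-1-ylidene]furan-2(5H)-one | OC/C=C(C)/C=C1C=C(Br)C(=O)O/1
F2 | step 20 | (5Z)-5-[(2E)-4-hydroxy-2-methylbut-2-en-1-ylidene]-3-[(E)-2-[(1S,2S,4R)-1,2,4-trihydroxy-2,6,6-trimethylcyclohexyl]ethenyl]furan-2(5H)-one | OC/C=C(C)/C=C1C=C(/C=C/[C@]2(O)C(C)(C)C[C@@H](O)C[C@]2(C)O)C(=O)O/1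
F3 | step 20 | (2E)-3-methyl-4-[(2Z)-5-oxo-4-[(E)-2-[(1S,2S,4R)-1,2,4-trihydroxy-2,6,6-trimethylcyclohexyl]ethenyl]furan-2(5H)-ylidene]but-2-enal | O=C/C=C(C)/C=C1C=C(/C=C/[C@]2(O)C(C)(C)C[C@@H](O)C[C@]2(C)O)C(=O)O/1
F4 | step 20 | (5Z)-5-[(2E,4E)-5-iodo-2-methylpenta-2,4-dien-1-ylidene]-3-[(E)-2-[(1S,2S,4R)-1,2,4-trihydroxy-2,6,6-trimethylcyclohexyl]ethenyl]furan-2(5H)-one | I/C=C/C=C(C)/C=C1C=C(/C=C/[C@]2(O)C(C)(C)C[C@@H](O)C[C@]2(C)O)C(=O)O/1
F5 | step 20 | tert-butyldimethyl{[(1R)-3,5,5-trimethyl-4-[(3E,5E)-3-methyl-6-(tributylstannyl)hexa-3,5-dien-1-yn-1-yl]cyclohex-3-en-1-yl]oxy}silane | CC1=C(C#C/C(C)=C/C=C/[Sn](CCCC)(CCCC)CCCC)C(C)(C)C[C@H](O[Si](C)(C)C(C)(C)C)C1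
F6 | step 20 | tert-butyldimethylsilyl ether of 26 at the ring-C hydroxyl | CC1=C(C#C/C(C)=C/C=C/C=C/C=C(C)/C=C2C=C(/C=C/[C@]3(O)C(C)(C)C[C@@H](O)C[C@]3(C)O)C(=O)O/2)C(C)(C)C[C@H](O[Si](C)(C)C(C)(C)C)C1
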